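**Assumption:** quinic acid numbering is used throughout (C1 carries OH and CO2H; 3-OH is cis to 4-OH; 5-OH is trans to 4-OH and cis to CO2H). The target SMILES decodes to the natural (−)-quinic acid series with the esters on O4 and O5.

## Retrosynthetic overview

1. Target ⇒ one acid hydrolysis of a fully masked diester: phenols as acetates, 3-OH as formate, 1-OH/CO2H tied as a spiro-2,2-dimethyl-1,3-dioxolan-4-one.
2. Both ester C–O bonds ⇒ double acylation of a 4,5-trans-diol with (E)-4-acetoxycinnamoyl chloride (from p-coumaric acid).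
3. That diol ⇒ (−)-quinic acid by a one-pot double cyclisation followed in the same flask by regioselective opening of one of the new rings.
4. Ring order: the cyclohexane and both arenes are bought. In the key operation the cis-fused 3,4-orthoformate (2-methoxy-1,3-dioxolane) ring closes first and the spiro-dioxolanone ring second. The orthoformate ring is opened at once (axial 3-formate, free 4-OH); the dioxolanone ring is opened in the last step.

## Route

**Step 1**
Reactants: 1 (−)-quinic acid
Product: 4 3-O-formylquinic acid acetonide (spiro-2,2-dimethyl-1,3-dioxolan-4-one across 1-OH/CO2H; free 4-OH and 5-OH), via quinic acid 3,4-orthoformate 2 (not isolated), via orthoformate spiro-dioxolanone 3 (not isolated)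
Conditions: HC(OMe)3 (1.2 equiv), CSA (5 mol %), 5 Å MS, DMF, rt; then 2-methoxypropene (1.5 equiv), 0 °C to rt; then AcOH/NaOAc buffer (pH 4.5), THF–H2O, 0 °C
Reagents that add atoms: trimethyl orthoformate COC(OC)OC; 2-methoxypropene COC(C)=C; water O
Why: Proposed new method: the more electrophilic orthoformate first ties the cis-3,4-diol into a cis-fused 2-methoxy-1,3-dioxolane (orthoester exchange), the carboxylic acid then adds to the enol ether and the tertiary 1-OH closes the spiro-dioxolanone (closest known reaction: the one-pot kinetic double acetonide formation of quinic acid with 2,2-dimethoxypropane), and buffered hydrolysis of the orthoformate follows the axial-ester/equatorial-alcohol rule of cyclic orthoester hydrolysis, so the formyl group ends on the axial 3-O and the equatorial 4-OH is released in the chair with O4/O5 equatorial; no stereocentre of 1 is touched.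

**Step 2**
Reactants: 5 p-coumaric acid
Product: 6 (E)-4-acetoxycinnamic acid
Conditions: Ac2O, aq. NaOH, 0 °C; then aq. HCl
Reagents that add atoms: acetic anhydride CC(=O)OC(C)=O
Why: Schotten–Baumann O-acetylation of the phenoxide in water, where the carboxylate is not activated and the E-alkene is untouched.

**Step 3**
Reactants: 4 3-O-formylquinic acid acetonide; 6 (E)-4-acetoxycinnamic acid (2.5 equiv)
Product: 8 4,5-bis-O-[(E)-4-acetoxycinnamoyl]-3-O-formylquinic acid acetonide, via (E)-4-acetoxycinnamoyl chloride 7 (not isolated)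
Conditions: 6, (COCl)2, DMF (cat.), CH2Cl2, 0 °C to rt, evaporate; then 4, pyridine, DMAP (cat.), CH2Cl2, −20 °C to 0 °C
Reagents that add atoms: none
Why: DMAP-catalysed acid chloride esterification of the trans-diequatorial 4,5-diol, the only free hydroxyls because O1 and CO2H are locked in the dioxolanone and O3 carries the formate; low temperature and fast acyl transfer limit formyl migration, and no stereocentre or alkene geometry changes.

**Step 4**
Reactants: 8 4,5-bis-O-[(E)-4-acetoxycinnamoyl]-3-O-formylquinic acid acetonide
Product: 9 target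
Conditions: 1 M aq. HCl–THF (1:3), rt, 3–5 d
Reagents that add atoms: none
Why: Acid-catalysed hydrolysis cleaves the acylal-type acetonide, the formate and the phenolic acetates faster than the conjugated secondary cinnamate esters (the same acid deprotection is established for acetonide/aryl-acetate-protected caffeoylquinates), and acid does not promote acyl migration or touch any stereocentre.

## Compound list

1 | (−)-quinic acid, (1S,3R,4S,5R)-1,3,4,5-tetrahydroxycyclohexane-1-carboxylic acid | O[C@@H]1[C@H](O)C[C@@](O)(C(=O)O)C[C@H]1O | starting material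
2 | quinic acid 3,4-orthoformate: cis-fused 2-methoxy-1,3-dioxolane across O3/O4, epimer mixture at the orthoformate carbon, C1/C3/C4/C5 as in 1 | COC2O[C@@H]1[C@H](O2)C[C@@](O)(C(=O)O)C[C@H]1O | intermediate (not isolated)
3 | orthoformate spiro-dioxolanone: as 2, with 1-OH and CO2H closed to a spiro-2,2-dimethyl-1,3-dioxolan-4-one; free 5-OH | COC2O[C@@H]1[C@H](O2)C[C@@]3(C(=O)OC(C)(C)O3)C[C@H]1O | intermediate (not isolated)
4 | 3-O-formylquinic acid acetonide: spiro-2,2-dimethyl-1,3-dioxolan-4-one at C1, formate on O3, free 4-OH and 5-OH, configuration of 1 | O[C@@H]1[C@H](OC=O)C[C@@]2(C(=O)OC(C)(C)O2)C[C@H]1O | intermediate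
5 | p-coumaric acid, (E)-3-(4-hydroxyphenyl)prop-2-enoic acid | OC(=O)/C=C/c1ccc(O)cc1 | starting material
6 | (E)-3-(4-acetoxyphenyl)prop-2-enoic acid | CC(=O)Oc1ccc(/C=C/C(=O)O)cc1 | intermediate
7 | (E)-3-(4-acetoxyphenyl)prop-2-enoyl chloride | CC(=O)Oc1ccc(/C=C/C(=O)Cl)cc1 | intermediate (not isolated)
8 | 4,5-bis-O-[(E)-4-acetoxycinnamoyl]-3-O-formylquinic acid acetonide (spiro-dioxolanone at C1), configuration of 1 | O=C(/C=C/c1ccc(OC(C)=O)cc1)O[C@@H]1[C@H](OC=O)C[C@@]2(C(=O)OC(C)(C)O2)C[C@H]1OC(=O)/C=C/c1ccc(OC(C)=O)cc1 | intermediate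
9 | (1S,3R,4R,5R)-1,3-dihydroxy-4,5-bis{[(2E)-3-(4-hydroxyphenyl)prop-2-enoyl]oxy}cyclohexane-1-carboxylic acid (quinic acid numbering) | O=C(/C=C/c1ccc(O)cc1)O[C@@H]1[C@H](O)C[C@@](O)(C(=O)O)C[C@H]1OC(=O)/C=C/c1ccc(O)cc1 | target

## Step count and risks

Total steps: 4. Longest linear sequence: 3 steps (1 → 4 → 8 → 9; equally 5 → 6 → 8 → 9).

**Most likely to fail, first: step 1.** The two acetal-type rings may scramble (bis-acetonide or bis-orthoformate), or the orthoformate may open to the 4-formate. Fallback, setting out from 1 and coming back to the route at 9: replace the double acetal logic by a lactone and a silyl ether, whose regiocontrol is independent of the orthoester opening. Azeotropic lactonisation of 1 (TsOH cat., toluene–DMF, reflux) gives 1,5-quinide F1. TBSCl/imidazole in DMF at 0 °C silylates its equatorial 3-OH to give 3-O-TBS-1,5-quinide F2. NaOMe in MeOH at 0 °C opens the lactone to methyl 3-O-TBS-quinate F3. Acylation of its 4,5-diol with 7 under the conditions of step 3 gives methyl 4,5-bis-O-[(E)-4-acetoxycinnamoyl]-3-O-TBS-quinate F4. Prolonged aqueous HCl–THF then removes the silyl ether, the aryl acetates and the methyl ester to give 9.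

**Second: step 3.** The formate may migrate from O3 to O4 under the basic acylation conditions, or the flanked 4-OH may react sluggishly. Fallback, setting out from 4 and coming back to the route at 9: build the cinnamate C=C bonds on the diol instead of transferring preformed acyl groups. Heating 4 with Meldrum's acid (toluene, 90 °C, no base) gives the 4,5-bis(hydrogen malonate) of 3-O-formylquinic acid acetonide F5. A double Knoevenagel–Doebner condensation with 4-hydroxybenzaldehyde (pyridine, β-alanine cat., 50 °C) gives the E,E-configured 3-O-formyl acetonide derivative F6 of the target with free phenols. The aqueous HCl–THF treatment of step 4, now short because no aryl acetate is present, gives 9.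

**Third: step 4.** The slow acid cleavage of the aryl acetates may cost some cinnamate ester or allow acyl migration. Fallback, setting out from 8 and coming back to the route at 9: split the deprotection into two chemically different stages. A few hours of 1 M aq. HCl–THF remove only the acetonide and the formate to give 4,5-bis-O-[(E)-4-acetoxycinnamoyl]quinic acid F7. NH4OAc in aqueous MeOH at rt then cleaves the two phenolic acetates under near-neutral conditions to give 9.

## Further compounds

F1 | step 1 | 1,5-quinide (quinic acid 1,5-lactone) | O[C@@H]1[C@H](O)C[C@]2(O)C[C@H]1OC2=O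
F2 | step 1 | 3-O-tert-butyldimethylsilyl-1,5-quinide | O[C@@H]1[C@H](O[Si](C)(C)C(C)(C)C)C[C@]2(O)C[C@H]1OC2=O
F3 | step 1 | methyl 3-O-tert-butyldimethylsilylquinate | O[C@@H]1[C@H](O[Si](C)(C)C(C)(C)C)C[C@@](O)(C(=O)OC)C[C@H]1O
F4 | step 1 | methyl 4,5-bis-O-[(E)-4-acetoxycinnamoyl]-3-O-tert-butyldimethylsilylquinate | O=C(/C=C/c1ccc(OC(C)=O)cc1)O[C@@H]1[C@H](O[Si](C)(C)C(C)(C)C)C[C@@](O)(C(=O)OC)C[C@H]1OC(=O)/C=C/c1ccc(OC(C)=O)cc1
F5 | step 3 | 4,5-bis-O-(carboxyacetyl)-3-O-formylquinic acid acetonide (bis hydrogen malonate) | O=C(O)CC(=O)O[C@@H]1[C@H](OC=O)C[C@@]2(C(=O)OC(C)(C)O2)C[C@H]1OC(=O)CC(=O)O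
F6 | step 3 | 3-O-formyl acetonide derivative of the target | O=C(/C=C/c1ccc(O)cc1)O[C@@H]1[C@H](OC=O)C[C@@]2(C(=O)OC(C)(C)O2)C[C@H]1OC(=O)/C=C/c1ccc(O)cc1
F7 | step 4 | 4,5-bis-O-[(E)-4-acetoxycinnamoyl]quinic acid | O=C(/C=C/c1ccc(OC(C)=O)cc1)O[C@@H]1[C@H](O)C[C@@](O)(C(=O)O)C[C@H]1OC(=O)/C=C/c1ccc(OC(C)=O)cc1
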